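**Plan**

1. Ring letters: A = pentaoxygenated benzene of the dioxin, B = 1,4-dioxin, C = central benzene shared by B and the furan, D = outer benzo ring of the furan, E = phenoxy on D, F = phenoxy on A. Rings C and D carry dibenzofuran numbers (bay carbons C1 and C9, C6 next to the furan oxygen).
2. Cuts, last made first: nine O–CH3 bonds; the ring F–O–ring A ether; the ring B C–O bond at bay carbon C1; the bond from the C2 oxygen to ring A; C8–C9 of ring D; the side-chain C6–C7 and C6–O(ring E) bonds; C1–Br; the furan C–C and C–O bonds.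
3. Enabling feature: ring D is a resorcinol (OH on C7 and C9). Its C6 lies between the furan-oxygen carbon C5a and C7–OH and bears the crowded O–ring E ether, so C6 can begin as an sp3 carbon between furan C2 and a ketone (C7), with C8 as the ketone methyl and C9 as the ester carbon on furan C3.
4. Forward order: furan plus ring C (quinone/β-keto ester annulation), ring E by SN2 under base only, ring D by Claisen aromatisation, ring A by SNAr, ring B by CuI closure, ring F by CuI arylation, global demethylation.
5. Ring A is symmetric about the axis through its C–H and the para C–O(ring C). A symmetric 2-fluoroisophthalaldehyde, whose two CHO groups become the two flanking OH groups by Baeyer–Villiger oxidation, therefore removes every regiochemical question from the dioxin annulation.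
6. Stereochemistry: the target is achiral. The only stereocentre on the way (the future C6 in 10, racemic) is erased when ring D aromatises.

Key step: step 7

Assumption: 1, 2, 8, 15 and 22 are bought, lithium diisopropylamide is used as a bought solution, and racemic compounds are written without a stereo descriptor in their SMILES.

**Route**

Step 1
Reactants: 1 2-methoxy-1,4-benzoquinone; 2 methyl acetoacetate
Product: 4 methyl 5-hydroxy-6-methoxy-2-methyl-1-benzofuran-3-carboxylate, via hydroquinone Michael adduct 3 (not isolated)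
Conditions: Cu(OTf)2 (10 mol %), toluene, 80 °C
Reagents that add atoms: none
Why: In this benzofuran variant of the Nenitzescu reaction the β-keto ester adds in Michael fashion to quinone C5 (para to the methoxy-bearing carbon, the only ring position not deactivated by the vinylogous ester), and hydroquinone 3 then cyclodehydrates onto the ketone in a redox-neutral sequence.

Step 2
Reactants: 4 methyl 5-hydroxy-6-methoxy-2-methyl-1-benzofuran-3-carboxylate
Product: 5 methyl 4-bromo-5-hydroxy-6-methoxy-2-methyl-1-benzofuran-3-carboxylate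
Conditions: NBS (1.0 equiv), MeCN, 0 °C
Reagents that add atoms: N-bromosuccinimide O=C1CCC(=O)N1Br
Why: In this electrophilic aromatic bromination the free C5 hydroxyl directs ortho, C6 is blocked by methoxy and the para position is the ring fusion, so bromine should enter at C4 with the same ortho-to-OH preference that guaiacol-type phenols such as vanillin show.

Step 3
Reactants: 5 methyl 4-bromo-5-hydroxy-6-methoxy-2-methyl-1-benzofuran-3-carboxylate
Product: 6 methyl 4-bromo-6-methoxy-2-methyl-5-(triisopropylsilyloxy)-1-benzofuran-3-carboxylate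
Conditions: TIPSOTf, 2,6-lutidine, CH2Cl2, 0 °C to rt
Reagents that add atoms: triisopropylsilyl triflate CC(C)[Si](OS(=O)(=O)C(F)(F)F)(C(C)C)C(C)C
Why: Silylation of a hindered phenol with the reactive silyl triflate gives an ether that should tolerate radical bromination, carbonate, amide bases and methylation, and that fluoride later removes without touching the aryl bromide.

Step 4
Reactants: 6 methyl 4-bromo-6-methoxy-2-methyl-5-(triisopropylsilyloxy)-1-benzofuran-3-carboxylate
Product: 7 methyl 4-bromo-2-(bromomethyl)-6-methoxy-5-(triisopropylsilyloxy)-1-benzofuran-3-carboxylate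
Conditions: NBS (1.05 equiv), AIBN (5 mol %), PhCF3, 85 °C
Reagents that add atoms: N-bromosuccinimide O=C1CCC(=O)N1Br
Why: This is a Wohl–Ziegler bromination of the C2 methyl group, the only allylic/benzylic C–H in 6 and the usual radical site of 2-methylbenzofuran-3-carboxylates, with the non-polar medium holding back ionic attack at C7.

Step 5
Reactants: 7 methyl 4-bromo-2-(bromomethyl)-6-methoxy-5-(triisopropylsilyloxy)-1-benzofuran-3-carboxylate; 8 3,5-dimethoxyphenol
Product: 9 methyl 4-bromo-2-[(3,5-dimethoxyphenoxy)methyl]-6-methoxy-5-(triisopropylsilyloxy)-1-benzofuran-3-carboxylate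
Conditions: K2CO3, acetone, 50 °C
Reagents that add atoms: none
Why: A Williamson ether synthesis (SN2) at a primary furfuryl-type bromide builds the future C6–O–ring E ether at an sp3 carbon, with no aryl coupling and without the acid that would cyclodehydrate aryloxy carbonyl compounds of so electron-rich a phenol.

Step 6
Reactants: 9 methyl 4-bromo-2-[(3,5-dimethoxyphenoxy)methyl]-6-methoxy-5-(triisopropylsilyloxy)-1-benzofuran-3-carboxylate
Product: 10 (±)-methyl 4-bromo-2-[1-(3,5-dimethoxyphenoxy)-2-oxopropyl]-6-methoxy-5-(triisopropylsilyloxy)-1-benzofuran-3-carboxylate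
Conditions: LiN(iPr)2 (1.2 equiv), THF, −78 °C; MeC(O)N(OMe)Me, −78 to −20 °C; cold 1 M HCl
Reagents that add atoms: N-methoxy-N-methylacetamide CC(=O)N(C)OC
Why: Lateral (vinylogous) deprotonation of the CH2 group conjugated with the C3 ester gives a dienolate that reacts at the exocyclic carbon to restore the furan, the chelated tetrahedral adduct of the Weinreb ketone synthesis blocks over-addition and early proton transfer, and the new stereocentre forms as a racemate.

Step 7
Reactants: 10 (±)-methyl 4-bromo-2-[1-(3,5-dimethoxyphenoxy)-2-oxopropyl]-6-methoxy-5-(triisopropylsilyloxy)-1-benzofuran-3-carboxylate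
Product: 12 1-bromo-6-(3,5-dimethoxyphenoxy)-3-methoxy-2-(triisopropylsilyloxy)dibenzo[b,d]furan-7,9-diol, via cyclic 1,3-diketone tautomer 11 (not isolated)
Conditions: LiN(iPr)2 (3.5 equiv), THF, −78 to 0 °C; 1 M HCl
Reagents that add atoms: none
Why: The first equivalent of LiN(iPr)2 takes the acidic methine proton (flanked by furan C2, the ketone and the aryloxy oxygen) and a further equivalent deprotonates the methyl group of this enolate, the same second deprotonation that gives β-keto ester dianions, so the terminal carbon becomes the most nucleophilic site. That carbon adds to the ester carbonyl on furan C3 in a 6-exo-trig closure, methoxide leaves, and diketone 11 is deprotonated at C8 and tautomerises to the resorcinolate, so one C–C bond (C8–C9) and ring D are formed and the sequence cannot revert. The closest known reaction type is the Claisen (Dieckmann-type) cyclisation of aryl esters bearing an ortho 2-oxopropyl group to 1,3-dihydroxyarenes, as used in biomimetic syntheses of naphthalene-1,3-diols. Two selectivities are needed, methyl versus methine carbon and carbon versus oxygen acylation: the methine carbon could only close a four-membered ring, lithium chelation between the enolate oxygen and the aryloxy oxygen fixes the enolate geometry that points the CH2 terminus rather than the oxygen at the ester, and any enol lactone that forms is reopened by methoxide whereas aromatisation is final. The C4 bromine twists the ester out of the furan plane, which keeps it electrophilic despite the neighbouring enolate and turns its π* orbital towards the side chain. No stereocentre is created; the racemic centre of 10 becomes the sp2 carbon C6.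

Step 8
Reactants: 12 1-bromo-6-(3,5-dimethoxyphenoxy)-3-methoxy-2-(triisopropylsilyloxy)dibenzo[b,d]furan-7,9-diol
Product: 13 1-bromo-6-(3,5-dimethoxyphenoxy)-3,7,9-trimethoxy-2-(triisopropylsilyloxy)dibenzo[b,d]furan
Conditions: MeI (excess), K2CO3, acetone, 50 °C
Reagents that add atoms: iodomethane CI
Why: Williamson O-methylation caps both ring D phenols, so that the ring C oxygen is the only free phenol after desilylation.

Step 9
Reactants: 13 1-bromo-6-(3,5-dimethoxyphenoxy)-3,7,9-trimethoxy-2-(triisopropylsilyloxy)dibenzo[b,d]furan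
Product: 14 1-bromo-6-(3,5-dimethoxyphenoxy)-3,7,9-trimethoxydibenzo[b,d]furan-2-ol
Conditions: Bu4NF, AcOH, THF, 0 °C
Reagents that add atoms: none
Why: Buffered fluoride cleavage of the Si–O bond is orthogonal to the aryl bromide, the methyl ethers and the diaryl ether.

Step 10
Reactants: 15 1-fluoro-3,5-dimethoxybenzene
Product: 17 2-fluoro-4,6-dimethoxybenzene-1,3-dicarbaldehyde, via 2-fluoro-4,6-dimethoxybenzaldehyde 16 (not isolated)
Conditions: Cl2CHOMe (5 equiv), TiCl4 (5 equiv), CH2Cl2, 0 °C to reflux; ice–water
Reagents that add atoms: dichloromethyl methyl ether COC(Cl)Cl; water O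
Why: In this twofold Rieche formylation each substitution goes para to one methoxy and ortho to the other, that is to the two equivalent positions next to fluorine, as known for 5-substituted 1,3-dimethoxybenzenes and for the second formylation of 2,4-dimethoxybenzaldehyde.

Step 11
Reactants: 14 1-bromo-6-(3,5-dimethoxyphenoxy)-3,7,9-trimethoxydibenzo[b,d]furan-2-ol; 17 2-fluoro-4,6-dimethoxybenzene-1,3-dicarbaldehyde
Product: 18 2-{[1-bromo-6-(3,5-dimethoxyphenoxy)-3,7,9-trimethoxydibenzo[b,d]furan-2-yl]oxy}-4,6-dimethoxybenzene-1,3-dicarbaldehyde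
Conditions: Cs2CO3, DMF, 80 °C
Reagents that add atoms: none
Why: In this nucleophilic aromatic substitution the fluoride of 17 is ortho to two formyl groups that both stabilise the Meisenheimer adduct, fluoride is by far the best leaving group on the ring, the small fluorine admits the hindered phenoxide from above the ring plane, and the symmetry of 17 allows only one diaryl ether.

Step 12
Reactants: 18 2-{[1-bromo-6-(3,5-dimethoxyphenoxy)-3,7,9-trimethoxydibenzo[b,d]furan-2-yl]oxy}-4,6-dimethoxybenzene-1,3-dicarbaldehyde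
Product: 20 2-{[1-bromo-6-(3,5-dimethoxyphenoxy)-3,7,9-trimethoxydibenzo[b,d]furan-2-yl]oxy}-4,6-dimethoxybenzene-1,3-diol, via bis(formate) 19 (not isolated)
Conditions: mCPBA (3 equiv), CH2Cl2, rt; then K2CO3 (cat.), MeOH, Ar, rt
Reagents that add atoms: 3-chloroperoxybenzoic acid OOC(=O)c1cccc(Cl)c1
Why: Baeyer–Villiger oxidation of electron-rich ortho,ortho'-dioxygenated benzaldehydes goes with aryl migration to aryl formates (a Dakin-type outcome), and mild methanolysis then frees the two equivalent phenols flanking the new ether without touching the bromide or the methyl ethers.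

Step 13
Reactants: 20 2-{[1-bromo-6-(3,5-dimethoxyphenoxy)-3,7,9-trimethoxydibenzo[b,d]furan-2-yl]oxy}-4,6-dimethoxybenzene-1,3-diol
Product: 21 9-(3,5-dimethoxyphenoxy)-1,3,6,10,12-pentamethoxy[1]benzofuro[3,2-a]oxanthren-4-ol (rings A–E complete, one ring A hydroxyl next to the ring B oxygen free)
Conditions: CuI (20 mol %), N,N-dimethylglycine (40 mol %), Cs2CO3, dioxane, 110 °C, Ar
Reagents that add atoms: none
Why: An intramolecular Ullmann diaryl ether synthesis closes six-membered ring B at the bay carbon, either of the two equivalent phenoxides gives the same product, and the unactivated ring C rules out a Smiles rearrangement.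

Step 14
Reactants: 21 9-(3,5-dimethoxyphenoxy)-1,3,6,10,12-pentamethoxy[1]benzofuro[3,2-a]oxanthren-4-ol; 22 1-iodo-3,5-dimethoxybenzene
Product: 23 4,9-bis(3,5-dimethoxyphenoxy)-1,3,6,10,12-pentamethoxy[1]benzofuro[3,2-a]oxanthrene
Conditions: CuI (10 mol %), picolinic acid (20 mol %), K3PO4, DMSO, 90 °C
Reagents that add atoms: none
Why: This is a ligand-accelerated Ullmann ether synthesis between the one remaining ortho,ortho'-disubstituted phenol and an unhindered aryl iodide, a pairing for which the CuI/picolinic acid system is established.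

Step 15
Reactants: 23 4,9-bis(3,5-dimethoxyphenoxy)-1,3,6,10,12-pentamethoxy[1]benzofuro[3,2-a]oxanthrene
Product: 24 phlorofucofuroeckol A
Conditions: BBr3 (excess), CH2Cl2, −78 °C to rt; then H2O
Reagents that add atoms: none
Why: In this Lewis-acid ether cleavage bromide attacks the methyl carbon of all nine aryl methyl ethers, whereas the diaryl ether, dioxin and furan C–O bonds offer no sp3 carbon and should remain intact.

**Compound list**

1 | 2-methoxy-1,4-benzoquinone | COC1=CC(=O)C=CC1=O | starting material
2 | methyl acetoacetate | COC(=O)CC(C)=O | starting material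
3 | methyl 2-(2,5-dihydroxy-4-methoxyphenyl)-3-oxobutanoate (racemic, not isolated) | COC(=O)C(C(C)=O)c1cc(O)c(OC)cc1O | intermediate
4 | methyl 5-hydroxy-6-methoxy-2-methyl-1-benzofuran-3-carboxylate | COC(=O)c1c(C)oc2cc(OC)c(O)cc12 | intermediate
5 | methyl 4-bromo-5-hydroxy-6-methoxy-2-methyl-1-benzofuran-3-carboxylate | COC(=O)c1c(C)oc2cc(OC)c(O)c(Br)c12 | intermediate
6 | methyl 4-bromo-6-methoxy-2-methyl-5-(triisopropylsilyloxy)-1-benzofuran-3-carboxylate | COC(=O)c1c(C)oc2cc(OC)c(O[Si](C(C)C)(C(C)C)C(C)C)c(Br)c12 | intermediate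
7 | methyl 4-bromo-2-(bromomethyl)-6-methoxy-5-(triisopropylsilyloxy)-1-benzofuran-3-carboxylate | COC(=O)c1c(CBr)oc2cc(OC)c(O[Si](C(C)C)(C(C)C)C(C)C)c(Br)c12 | intermediate
8 | 3,5-dimethoxyphenol | COc1cc(O)cc(OC)c1 | starting material
9 | methyl 4-bromo-2-[(3,5-dimethoxyphenoxy)methyl]-6-methoxy-5-(triisopropylsilyloxy)-1-benzofuran-3-carboxylate | COC(=O)c1c(COc2cc(OC)cc(OC)c2)oc2cc(OC)c(O[Si](C(C)C)(C(C)C)C(C)C)c(Br)c12 | intermediate
10 | (±)-methyl 4-bromo-2-[1-(3,5-dimethoxyphenoxy)-2-oxopropyl]-6-methoxy-5-(triisopropylsilyloxy)-1-benzofuran-3-carboxylate | COC(=O)c1c(C(Oc2cc(OC)cc(OC)c2)C(C)=O)oc2cc(OC)c(O[Si](C(C)C)(C(C)C)C(C)C)c(Br)c12 | intermediate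
11 | 1-bromo-6-(3,5-dimethoxyphenoxy)-3-methoxy-2-(triisopropylsilyloxy)-6,8-dihydrodibenzo[b,d]furan-7,9-dione (racemic, labile centre, not isolated) | O=C1CC(=O)c2c(oc3cc(OC)c(O[Si](C(C)C)(C(C)C)C(C)C)c(Br)c23)C1Oc1cc(OC)cc(OC)c1 | intermediate
12 | 1-bromo-6-(3,5-dimethoxyphenoxy)-3-methoxy-2-(triisopropylsilyloxy)dibenzo[b,d]furan-7,9-diol | CC(C)[Si](Oc1c(OC)cc2oc3c(Oc4cc(OC)cc(OC)c4)c(O)cc(O)c3c2c1Br)(C(C)C)C(C)C | intermediate
13 | 1-bromo-6-(3,5-dimethoxyphenoxy)-3,7,9-trimethoxy-2-(triisopropylsilyloxy)dibenzo[b,d]furan | CC(C)[Si](Oc1c(OC)cc2oc3c(Oc4cc(OC)cc(OC)c4)c(OC)cc(OC)c3c2c1Br)(C(C)C)C(C)C | intermediate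
14 | 1-bromo-6-(3,5-dimethoxyphenoxy)-3,7,9-trimethoxydibenzo[b,d]furan-2-ol | COc1cc2oc3c(Oc4cc(OC)cc(OC)c4)c(OC)cc(OC)c3c2c(Br)c1O | intermediate
15 | 1-fluoro-3,5-dimethoxybenzene | COc1cc(F)cc(OC)c1 | starting material
16 | 2-fluoro-4,6-dimethoxybenzaldehyde (not isolated) | COc1cc(F)c(C=O)c(OC)c1 | intermediate
17 | 2-fluoro-4,6-dimethoxybenzene-1,3-dicarbaldehyde | COc1cc(OC)c(C=O)c(F)c1C=O | intermediate
18 | 2-{[1-bromo-6-(3,5-dimethoxyphenoxy)-3,7,9-trimethoxydibenzo[b,d]furan-2-yl]oxy}-4,6-dimethoxybenzene-1,3-dicarbaldehyde | COc1cc(OC)c(C=O)c(Oc2c(OC)cc3oc4c(Oc5cc(OC)cc(OC)c5)c(OC)cc(OC)c4c3c2Br)c1C=O | intermediate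
19 | 2-{[1-bromo-6-(3,5-dimethoxyphenoxy)-3,7,9-trimethoxydibenzo[b,d]furan-2-yl]oxy}-4,6-dimethoxybenzene-1,3-diyl diformate (not isolated) | COc1cc(OC)c(OC=O)c(Oc2c(OC)cc3oc4c(Oc5cc(OC)cc(OC)c5)c(OC)cc(OC)c4c3c2Br)c1OC=O | intermediate
20 | 2-{[1-bromo-6-(3,5-dimethoxyphenoxy)-3,7,9-trimethoxydibenzo[b,d]furan-2-yl]oxy}-4,6-dimethoxybenzene-1,3-diol | COc1cc(OC)c(O)c(Oc2c(OC)cc3oc4c(Oc5cc(OC)cc(OC)c5)c(OC)cc(OC)c4c3c2Br)c1O | intermediate
21 | 9-(3,5-dimethoxyphenoxy)-1,3,6,10,12-pentamethoxy[1]benzofuro[3,2-a]oxanthren-4-ol | Oc1c(OC)cc(OC)c2c1Oc1c(OC)cc3oc4c(Oc5cc(OC)cc(OC)c5)c(OC)cc(OC)c4c3c1O2 | intermediate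
22 | 1-iodo-3,5-dimethoxybenzene | COc1cc(I)cc(OC)c1 | starting material
23 | 4,9-bis(3,5-dimethoxyphenoxy)-1,3,6,10,12-pentamethoxy[1]benzofuro[3,2-a]oxanthrene | COc1cc(OC)cc(Oc2c(OC)cc(OC)c3c2Oc2c(OC)cc4oc5c(Oc6cc(OC)cc(OC)c6)c(OC)cc(OC)c5c4c2O3)c1 | intermediate
24 | phlorofucofuroeckol A | Oc1cc(O)cc(Oc2c(O)cc(O)c3c2Oc2c(O)cc4oc5c(Oc6cc(O)cc(O)c6)c(O)cc(O)c5c4c2O3)c1 | target

**Step count**

Total step count: 15. Longest linear sequence: 14 steps (steps 1–9 and 11–15); step 10 is the side branch.

**Steps most likely to fail**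

1. Step 7.
- What may go wrong: the base may be used up by the methine proton without the second deprotonation following. Alternatively, acylation at the enolate oxygen (enol lactonisation) may outrun C-acylation.
- The fallback sets out from 9 and comes back at 12. It keeps the same ring closure but makes the attacking carbon as acidic as the methine by means of a removable ester.
- The anion of 9 (LiN(iPr)2, THF, −78 °C) is carboxylated with CO2 to the racemic α-aryloxy acetic acid F1. CDI followed by Mg(O2CCH2CO2tBu)2 extends this by a magnesium malonate homologation to the racemic tert-butyl β-keto ester F2.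
- In F2 the nucleophilic carbon is a malonate-type CH2, so KOtBu in THF at 0 °C should close the same C8–C9 bond by an ordinary Dieckmann condensation and give the ring D tert-butyl ester F3.
- TFA with Et3SiH in CH2Cl2 cleaves the ester to the 2,6-dihydroxybenzoic acid F4, which should decarboxylate on gentle warming to 12.

2. Step 13.
- What may go wrong: copper may insert only slowly into the C1–Br bond, which is flanked by the ring A ether and the bay methoxy group. Protodebromination or oxidation of the electron-rich diol could then take over.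
- The fallback sets out from 20 and comes back at 21. It inverts the polarity of C1.
- Compound 20 is deprotonated twice with NaH, the bromide is exchanged with t-BuLi at −78 °C (a process little affected by crowding), and the aryllithium is trapped with B(OMe)3 to give, after mild acid, the boronic acid F5.
- Cu(OAc)2, pyridine, 4 Å molecular sieves, air, CH2Cl2, rt should then close ring B by an intramolecular Chan–Lam coupling, in which transmetalation to divalent copper takes the place of the insertion into C–Br.

3. Step 6.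
- What may go wrong: the hindered, stabilised α-aryloxy carbanion may add to the amide slowly or reversibly. Self-condensation of the anion with the ester of unreacted 9 is also possible.
- The fallback sets out from 6 and comes back at 10. It reverses the order of C–C and C–O bond formation.
- The unhindered anion of the C2 methyl group of 6 (LiN(iPr)2, −78 °C) is acylated with N-methoxy-N-methylacetamide to the 2-(2-oxopropyl) ketone F6.
- CuBr2 in EtOAc–CHCl3 at reflux brominates the doubly activated CH2 between furan and ketone to the racemic α-bromo ketone F7.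
- 3,5-Dimethoxyphenol 8 with K2CO3 in acetone then displaces the bromide by SN2 to give 10.

**Further compounds**

F1 | step 7 | (±)-2-[4-bromo-6-methoxy-3-(methoxycarbonyl)-5-(triisopropylsilyloxy)-1-benzofuran-2-yl]-2-(3,5-dimethoxyphenoxy)acetic acid | COC(=O)c1c(C(Oc2cc(OC)cc(OC)c2)C(O)=O)oc2cc(OC)c(O[Si](C(C)C)(C(C)C)C(C)C)c(Br)c12
F2 | step 7 | (±)-methyl 4-bromo-2-[4-tert-butoxy-1-(3,5-dimethoxyphenoxy)-2,4-dioxobutyl]-6-methoxy-5-(triisopropylsilyloxy)-1-benzofuran-3-carboxylate | COC(=O)c1c(C(Oc2cc(OC)cc(OC)c2)C(=O)CC(=O)OC(C)(C)C)oc2cc(OC)c(O[Si](C(C)C)(C(C)C)C(C)C)c(Br)c12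
F3 | step 7 | tert-butyl 1-bromo-6-(3,5-dimethoxyphenoxy)-7,9-dihydroxy-3-methoxy-2-(triisopropylsilyloxy)dibenzo[b,d]furan-8-carboxylate | CC(C)[Si](Oc1c(OC)cc2oc3c(Oc4cc(OC)cc(OC)c4)c(O)c(C(=O)OC(C)(C)C)c(O)c3c2c1Br)(C(C)C)C(C)C
F4 | step 7 | 1-bromo-6-(3,5-dimethoxyphenoxy)-7,9-dihydroxy-3-methoxy-2-(triisopropylsilyloxy)dibenzo[b,d]furan-8-carboxylic acid | CC(C)[Si](Oc1c(OC)cc2oc3c(Oc4cc(OC)cc(OC)c4)c(O)c(C(O)=O)c(O)c3c2c1Br)(C(C)C)C(C)C
F5 | step 13 | [2-(2,6-dihydroxy-3,5-dimethoxyphenoxy)-6-(3,5-dimethoxyphenoxy)-3,7,9-trimethoxydibenzo[b,d]furan-1-yl]boronic acid | COc1cc(OC)c(O)c(Oc2c(OC)cc3oc4c(Oc5cc(OC)cc(OC)c5)c(OC)cc(OC)c4c3c2B(O)O)c1O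
F6 | step 6 | methyl 4-bromo-6-methoxy-2-(2-oxopropyl)-5-(triisopropylsilyloxy)-1-benzofuran-3-carboxylate | COC(=O)c1c(CC(C)=O)oc2cc(OC)c(O[Si](C(C)C)(C(C)C)C(C)C)c(Br)c12
F7 | step 6 | (±)-methyl 4-bromo-2-(1-bromo-2-oxopropyl)-6-methoxy-5-(triisopropylsilyloxy)-1-benzofuran-3-carboxylate | COC(=O)c1c(C(Br)C(C)=O)oc2cc(OC)c(O[Si](C(C)C)(C(C)C)C(C)C)c(Br)c12
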